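## The problem

1. The target is one carbocycle, a cyclohex-3-ene with oxygen on every sp3 carbon. The ring is numbered C1 (quaternary carbinol carrying the C7H2OBz arm), C2 (CHOBz), C3=C4, C5 (CHOBz), C6 (CHOH). The configuration is (1R,2S,5S,6S): the C1 hydroxyl and the C2 benzoate lie on one face (β), the C5 benzoate and the C6 hydroxyl on the other (α).
2. Only C2 has to be bought. C5, C6 and C1 can be set relative to it if the ring is conformationally anchored while they form, and C3/C4, held as a cis-diol acetonide, can be that anchor.
3. Five oxygens must be told apart: benzoates on C7, C2 and C5 against a tertiary C1 hydroxyl and a secondary C6 hydroxyl that sits cis to the C5 benzoate. The order in which the hydroxyls appear therefore matters as much as any bond construction.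
4. In a chair anchored by the acetonide the C6 hydroxyl is axial and trans-diaxial to the C1 hydroxyl, so it is the less stable carbinol epimer and cannot be reached by equilibration.
5. The fragile features are the two allylic benzoates (ionisation, elimination towards an arene), benzoyl migration between the cis C5/C6 oxygens under base, and β-elimination across C5–C4 in any intermediate with a C6 carbonyl.
6. The enabling feature is that C6 lies between two carbinol carbons, C5 and C1. A one-carbon dinucleophile can be inserted between a C5 aldehyde and a C1 ketone, forming C5–C6 and C1–C6 and closing the ring in one operation; nitromethane does this, and its nitro group is a masked C6 oxygen.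
7. The open-chain partner C7–C1(=O)–C2(OR)–C3(O)–C4(O)–C5HO is a hexose skeleton with a carbonyl at each end of a 1,5-relationship, so a sugar can supply C2 in the right configuration and the C3/C4 cis-diol.

## Retrosynthesis

**Alkene from the cis-diol (20 ⇒ 19 ⇒ 18 ⇒ 17).** The C3=C4 π-bond is traced back to the C3–O and C4–O bonds of cyclic thionocarbonate 19, made from tetraol 18 and that from acetonide 17. Carrying the alkene through the route would forbid hydrogenolysis and expose two allylic benzoates to every later reagent. Keeping it as the acetonide avoids both and supplies the conformational anchor. The forward steps must thioacylate the cis-diol in preference to the hindered C6 and tertiary C1 hydroxyls, and eliminate at a temperature the allylic benzoates tolerate.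

**C6 carbinol last (17 ⇒ 16 ⇒ 15 ⇒ 14).** The C6–H bond is cut, giving ketone 16. Because the C6 hydroxyl then appears after all acylations, the three benzoates can be placed on tetraol ketone 15, where the only unreactive hydroxyl is the tertiary one. No selective acylation between C5 and C6 is needed, which a "reduce first" order would require. Tetraol 15 comes from dibenzyl ether 14 by hydrogenolysis, possible here because neither a nitro group nor an alkene is present. The reduction must deliver hydride to the β face of C6; the axial β hydroxyl on C1 is placed to do so.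

**Ketone from the nitro group (14 ⇒ 12).** The C6 carbonyl is traced to the C6 nitro group of 12 through nitronate 13. The two β-hydroxyls are deliberately left free: a retro-nitroaldol can then only return the same ring, whereas acylated β-oxygens would be eliminated as soon as the nitronate forms.

**The key cut (12 ⇒ 9 + 10).** Both bonds to C6 are cut, giving keto-aldehyde 9 and nitromethane 10. Cuts at C1–C2 or C4–C5 would need a carbon nucleophile within a polyoxygenated chain and would leave the quaternary centre unsolved. The cut at C6 removes the ring and three stereocentres at once and leaves an open chain whose only stereocentres are those of a sugar. The forward reaction must set C5 and C1 relative to C2; it is asked to do so under thermodynamic control in an anchored chair.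

**Keto-aldehyde from a sugar diacetonide (9 ⇒ 7 ⇒ 6 ⇒ 4 ⇒ 3 ⇒ 2 ⇒ 1).** Compound 9 can be read as a 6-aldehydo 2-ketohexose or, from the other end, as a 5-keto aldohexose of the D-lyxo series. The second reading is the practical one.

- In furanose diacetonide 1 the internal cis-acetonide already sits on the diol that becomes C3/C4.
- The terminal acetonide of 1 is the more labile one.
- The ring oxygen marks the hydroxyl that becomes the C2 ether.
- In the pyranose diacetonides of the ketose, by contrast, the ketal that would have to survive is the one that hydrolyses first.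

The aldehyde carbon is masked as a vinyl group (1 → 2), which frees the former ring oxygen for benzylation (3). The terminal acetonide is removed (4), the primary oxygen benzylated through stannylene 5 (6), the secondary alcohol oxidised (7), and the alkene cleaved through ozonide 8 to give 9.

## Roads not taken

**Alternative 1:** The ring is taken from an arene, and only the C5–O and C6–O bonds are made in the key step. Aerobic whole-cell oxidation of iodobenzene A1 by toluene dioxygenase gives diene diol A2.

- Merits: A2 is enantiopure, has the C5/C6 oxygens cis in the absolute configuration of the target, carries iodine at C1 as the handle for C7, and already contains C3=C4. A syn-dihydroxylation of C1=C2 anti to the protected diol would place the β oxygens on C1 and C2. No deoxygenation is needed, and the sequence could be roughly half as long as the one chosen.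
- Weak points: it needs a fermentation set-up. Once C7 is attached, the oxidant must choose the trisubstituted C1=C2 over the disubstituted C3=C4 of a conjugated diene, where steric and electronic preferences oppose each other. C5 and C6 arrive as an undifferentiated cis-diol, so the C5 benzoate / C6 hydroxyl pattern has to be won by a late selective acylation next to allylic esters.
- Comparison: this road is shorter and better on the alkene question. The chosen plan sets against it ordinary bench chemistry from a catalogue sugar, differentiation of all five oxygens by the order of events, and no diene regiochemistry to solve.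

**Alternative 2:** The C2–O and C3–O bonds are cut back to the achiral para-quinol A3. A chiral primary-amine salt with a peroxide oxidant epoxidises one of the two enantiotopic enone alkenes on the face of the C1 hydroxyl, giving epoxy quinol A4 with C1, C2 and C3 set.

- Merits: very short, catalytic, and the quaternary C1 with its benzoyloxymethyl arm is present from the start.
- Weak points: the step must distinguish two enantiotopic alkenes and two faces of a cross-conjugated dienone that carries a free tertiary hydroxyl and a base-sensitive ester, and this has no close model. A4 has oxygen on C2/C3 and a carbonyl at C4, whereas the target has oxygen on C2, C5 and C6 and the alkene at C3=C4. A Wharton-type transposition (whose nitrogen nucleophile threatens the benzoate) and a site- and face-selective syn-dihydroxylation of C5=C6 would have to follow, and then the same C5/C6 differentiation as in alternative 1.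
- Comparison: if the epoxidation were selective, this road would need fewer steps. The chosen plan sets against it an absolute configuration inherited from a sugar, and relative configurations that come from ring thermodynamics and an intramolecular hydride delivery.

**Alternative 3:** The C1–C2 bond is cut, with C3=C4 formed in the same event. Six-membered lactone A5 (C7 carbonyl, ring oxygen on C4, Z enol ether C3=C2 on C4) is converted into its silyl ketene acetal, which undergoes Ireland–Claisen ring contraction through a boat transition state to cyclohexene acid A6.

- Merits: the quaternary C1, the C2 stereocentre and the alkene arise in one stereospecific pericyclic step with chirality relayed from C4, and no late deoxygenation is needed.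
- Weak points: A5 has to be built over many steps from a rare sugar and must carry a geometrically pure Z enol ether, whose geometry defines C2. C7 arrives at the acid oxidation level. The p-methoxybenzyl ethers must be removed at allylic and tertiary positions. C5/C6 are again a cis-diol to be differentiated by selective benzoylation.
- Comparison: for C1/C2 this is the more elegant stereochemical relay, and it is as good or better on the alkene. The chosen plan sets against it a far cheaper precursor and a built-in differentiation of C5 and C6, and pays with a late deoxygenation and a Nef step.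

Key step: step 7

Assumption: compound 1 is bought as such (the catalogue diacetonide of D-mannose). All cyclitols are numbered as the target, β is the ring face of the C1 hydroxyl and α the opposite face.

## Route

Step 1
Reactants: 1 2,3:5,6-di-O-isopropylidene-α-D-mannofuranose
Product: 2 1,2-dideoxy-3,4:6,7-di-O-isopropylidene-D-manno-hept-1-enitol
Conditions: Ph3PCH3Br (2.5 equiv), KOtBu (2.5 equiv), THF, 0 °C → reflux
Reagents that add atoms: methyltriphenylphosphonium bromide, C[P+](c1ccccc1)(c1ccccc1)c1ccccc1.[Br-]
Why: Wittig methylenation of the aldehyde in equilibrium with the lactol (excess ylide first deprotonates the anomeric hydroxyl); no stereocentre is formed and the former ring oxygen emerges as the only free hydroxyl.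

Step 2
Reactants: 2 1,2-dideoxy-3,4:6,7-di-O-isopropylidene-D-manno-hept-1-enitol
Product: 3 5-O-benzyl-1,2-dideoxy-3,4:6,7-di-O-isopropylidene-D-manno-hept-1-enitol
Conditions: NaH, BnBr, Bu4NI (cat.), THF/DMF, 0 °C → rt
Reagents that add atoms: benzyl bromide, BrCc1ccccc1
Why: Williamson etherification of the single secondary alkoxide; acetonides and the terminal alkene are inert to these reagents.

Step 3
Reactants: 3 5-O-benzyl-1,2-dideoxy-3,4:6,7-di-O-isopropylidene-D-manno-hept-1-enitol
Product: 4 5-O-benzyl-1,2-dideoxy-3,4-O-isopropylidene-D-manno-hept-1-enitol
Conditions: AcOH/H2O (7:3), rt → 40 °C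
Reagents that add atoms: none
Why: Acid-catalysed ketal hydrolysis; the terminal monosubstituted dioxolane is cleaved markedly faster than the internal cis-disubstituted one, a standard selectivity of sugar diacetonides.

Step 4
Reactants: 4 5-O-benzyl-1,2-dideoxy-3,4-O-isopropylidene-D-manno-hept-1-enitol
Product: 6 5,7-di-O-benzyl-1,2-dideoxy-3,4-O-isopropylidene-D-manno-hept-1-enitol, via dibutylstannylene acetal 5 (not isolated)
Conditions: Bu2SnO, toluene, reflux (Dean–Stark); then BnBr, Bu4NBr, 90 °C
Reagents that add atoms: dibutyltin oxide, CCCC[Sn](=O)CCCC (atoms only in 5); benzyl bromide, BrCc1ccccc1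
Why: Stannylene acetal activation of the 1,2-diol followed by bromide-promoted alkylation, which places the benzyl group on the primary oxygen and leaves the secondary hydroxyl (the future C1) free.

Step 5
Reactants: 6 5,7-di-O-benzyl-1,2-dideoxy-3,4-O-isopropylidene-D-manno-hept-1-enitol
Product: 7 1,3-di-O-benzyl-6,7-dideoxy-4,5-O-isopropylidene-D-arabino-hept-6-en-2-ulose
Conditions: Dess–Martin periodinane, CH2Cl2, rt
Reagents that add atoms: none
Why: Dess–Martin oxidation of the secondary alcohol under near-neutral conditions, chosen so that the stereocentre α to the new ketone (the future C2) is not enolised.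

Step 6
Reactants: 7 1,3-di-O-benzyl-6,7-dideoxy-4,5-O-isopropylidene-D-arabino-hept-6-en-2-ulose
Product: 9 4,6-di-O-benzyl-2,3-O-isopropylidene-aldehydo-D-lyxo-hexos-5-ulose, via secondary ozonide 8 (not isolated)
Conditions: O3, CH2Cl2, −78 °C (indicator-dye end point); then PPh3, −78 °C → rt; used at once
Reagents that add atoms: ozone, [O-][O+]=O
Why: Ozonolysis of the monosubstituted alkene with reductive work-up; the alkene consumes ozone far faster than the benzyl ethers, and 9 is not stored because the α-alkoxy aldehyde is configurationally delicate.

Step 7
Reactants: 9 4,6-di-O-benzyl-2,3-O-isopropylidene-aldehydo-D-lyxo-hexos-5-ulose; 10 nitromethane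
Product: 12 6-nitrocyclitol diol (C7 and C2 benzyl ethers; C3/C4 acetonide; C1 and C5 hydroxyls; C6 nitro), via acyclic nitroaldol 11 (not isolated)
Conditions: MeNO2 (1.2 equiv), 1,8-diazabicyclo[5.4.0]undec-7-ene (0.2 equiv), THF, 0 °C → rt until equilibrated; AcOH quench
Reagents that add atoms: none
Why: The nitronate of 10 adds to the aldehyde (C5) to give 11, whose more acidic secondary nitro carbon is deprotonated again and adds to the C1 ketone, an α,α'-dialkoxy ketone activated towards addition. The closest known reaction type is the nitromethane cyclisation of sugar-derived dialdehydes to 2-nitro-1,3-diol cyclitols, here with a ketone as the second acceptor. The ring closes in the 6-(enolexo)-exo-trig mode through a chair. Both nitroaldol additions are reversible, and with catalytic amine the neutral nitro compound is the resting state, so the product ratio reflects chair stabilities and not those of a nitronate, in which allylic strain would push neighbouring groups axial. Only one chair keeps the C2 benzyloxy group and C3–O equatorial, and the cis-fused acetonide then fixes C4–O axial on the α face. In that chair the C6 nitro group is equatorial (β; the axial position is syn-axial to C4–O), the C5 hydroxyl is equatorial (α, trans to nitro), and C1 carries its larger CH2OBn arm equatorial (α) and its hydroxyl axial (β). The step needs the C1 and C5 configurations relative to C2, while C6 is erased in step 8. C5 is secured by a clear equatorial preference; C1 rests only on the modest size difference between CH2OBn and OH and is the point to watch.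

Step 8
Reactants: 12 6-nitrocyclitol diol
Product: 14 2,6-dihydroxy ketone (C6 carbonyl; otherwise as 12), via potassium nitronate 13 (not isolated)
Conditions: KOtBu (1.05 equiv), THF, −78 °C; then dimethyldioxirane in acetone, −78 → 0 °C; aq. NH4Cl
Reagents that add atoms: potassium tert-butoxide, CC(C)(C)[O-].[K+] (K+ only in 13); dimethyldioxirane, CC1(C)OO1
Why: Oxidative Nef reaction: the nitronate C=N bond is oxidised by the dioxirane and collapses to the ketone with loss of nitrite. With both β-hydroxyls free a retro-nitroaldol can only return the same ring, and C1 and C5 are not touched.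

Step 9
Reactants: 14 2,6-dihydroxy ketone
Product: 15 tetraol ketone (C7, C2, C5 and C1 hydroxyls; C3/C4 acetonide; C6 carbonyl)
Conditions: H2 (1 atm), 10% Pd/C, EtOAc/EtOH, rt
Reagents that add atoms: none
Why: Hydrogenolysis of both benzyl ethers, placed here because the nitro group is gone and the alkene is not yet present; the ketone and the acetonide are inert under neutral conditions.

Step 10
Reactants: 15 tetraol ketone
Product: 16 7,2,5-tri-O-benzoyl ketone (C1 hydroxyl free; C3/C4 acetonide)
Conditions: BzCl (3.5 equiv), pyridine, CH2Cl2, 0 °C → rt
Reagents that add atoms: benzoyl chloride, O=C(Cl)c1ccccc1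
Why: Acylation in pyridine esterifies the primary C7 and the two equatorial secondary hydroxyls (C2, C5), while the tertiary C1 hydroxyl does not react. No selectivity among secondary hydroxyls is needed because the C6 oxygen is still a carbonyl.

Step 11
Reactants: 16 7,2,5-tri-O-benzoyl ketone
Product: 17 7,2,5-tri-O-benzoyl-3,4-O-isopropylidene cyclitol (C1 hydroxyl β; C6 hydroxyl α)
Conditions: Me4NBH(OAc)3, MeCN/AcOH (1:1), −20 °C → rt
Reagents that add atoms: none
Why: Hydroxyl-directed reduction of the Saksena–Evans type: the axial β hydroxyl on C1 exchanges onto boron and delivers hydride intramolecularly to the β face of C6, so the new hydroxyl is α and axial, trans to the C1 hydroxyl and cis to the C5 benzoate. The acidic medium suppresses benzoyl migration from C5, and the reagent leaves esters alone.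

Step 12
Reactants: 17 7,2,5-tri-O-benzoyl-3,4-O-isopropylidene cyclitol
Product: 18 7,2,5-tri-O-benzoyl cyclitol tetraol (C1, C3, C4 and C6 hydroxyls)
Conditions: CF3CO2H/H2O (9:1), CH2Cl2, 0 °C → rt
Reagents that add atoms: none
Why: Acid hydrolysis of the cis-fused acetonide; benzoates and the tertiary alcohol are stable to aqueous acid, and acyl migration is slow under acidic conditions.

Step 13
Reactants: 18 7,2,5-tri-O-benzoyl cyclitol tetraol
Product: 19 3,4-O-thiocarbonyl derivative of 18 (cyclic thionocarbonate on the cis C3/C4 diol)
Conditions: 1,1'-thiocarbonyldiimidazole (1.2 equiv), THF, rt → 50 °C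
Reagents that add atoms: 1,1'-thiocarbonyldiimidazole, S=C(n1ccnc1)n1ccnc1
Why: First stage of the Corey–Winter olefination: the five-membered thionocarbonate closes on the cis-diol faster than the hindered axial C6 hydroxyl or the tertiary C1 hydroxyl is thioacylated. These two are trans-diaxial in the preferred chair and cannot bridge.

Step 14
Reactants: 19 3,4-O-thiocarbonyl derivative of 18
Product: 20 [(1R,2S,5S,6S)-2,5-bis(benzoyloxy)-1,6-dihydroxycyclohex-3-en-1-yl]methyl benzoate
Conditions: 1,3-dimethyl-2-phenyl-1,3,2-diazaphospholidine (3 equiv), THF, 40 °C
Reagents that add atoms: none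
Why: Corey–Winter olefination in its low-temperature diazaphospholidine (Corey–Hopkins) form: sulfur is abstracted and the resulting carbene loses CO2 by stereospecific syn cycloreversion to the cis C3=C4 alkene. The mild temperature spares the two allylic benzoates, and no stereocentre changes.

## Compound list

1 | 2,3:5,6-di-O-isopropylidene-α-D-mannofuranose | O[C@H]1O[C@H]([C@H]2COC(C)(C)O2)[C@@H]3OC(C)(C)O[C@H]13 | starting material
2 | 1,2-dideoxy-3,4:6,7-di-O-isopropylidene-D-manno-hept-1-enitol | C=C[C@H]1OC(C)(C)O[C@H]1[C@H](O)[C@H]2COC(C)(C)O2 | intermediate
3 | 5-O-benzyl-1,2-dideoxy-3,4:6,7-di-O-isopropylidene-D-manno-hept-1-enitol | C=C[C@H]1OC(C)(C)O[C@H]1[C@H](OCc2ccccc2)[C@H]3COC(C)(C)O3 | intermediate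
4 | 5-O-benzyl-1,2-dideoxy-3,4-O-isopropylidene-D-manno-hept-1-enitol | C=C[C@H]1OC(C)(C)O[C@H]1[C@H](OCc2ccccc2)[C@H](O)CO | intermediate
5 | 6,7-O-dibutylstannylene acetal of 4 | C=C[C@H]1OC(C)(C)O[C@H]1[C@H](OCc2ccccc2)[C@H]3CO[Sn](CCCC)(CCCC)O3 | intermediate (not isolated)
6 | 5,7-di-O-benzyl-1,2-dideoxy-3,4-O-isopropylidene-D-manno-hept-1-enitol | C=C[C@H]1OC(C)(C)O[C@H]1[C@H](OCc2ccccc2)[C@H](O)COCc3ccccc3 | intermediate
7 | 1,3-di-O-benzyl-6,7-dideoxy-4,5-O-isopropylidene-D-arabino-hept-6-en-2-ulose | C=C[C@H]1OC(C)(C)O[C@H]1[C@H](OCc2ccccc2)C(=O)COCc3ccccc3 | intermediate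
8 | secondary ozonide (1,2,4-trioxolane) of 7, ozonide carbon unassigned | C1OOC(O1)[C@H]2OC(C)(C)O[C@H]2[C@H](OCc3ccccc3)C(=O)COCc4ccccc4 | intermediate (not isolated)
9 | 4,6-di-O-benzyl-2,3-O-isopropylidene-aldehydo-D-lyxo-hexos-5-ulose (equally 1,3-di-O-benzyl-4,5-O-isopropylidene-6-aldehydo-D-fructose, keto form) | O=C[C@H]1OC(C)(C)O[C@H]1[C@H](OCc2ccccc2)C(=O)COCc3ccccc3 | intermediate
10 | nitromethane | C[N+](=O)[O-] | starting material
11 | acyclic nitroaldol: nitromethane adduct at the aldehyde of 9 (new carbinol drawn in the configuration that leads to 12; it equilibrates) | [O-][N+](=O)C[C@@H](O)[C@H]1OC(C)(C)O[C@H]1[C@H](OCc2ccccc2)C(=O)COCc3ccccc3 | intermediate (not isolated)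
12 | nitrocyclitol: C1 OH β and CH2OBn α; C2 OBn β; C3/C4 O-isopropylidene α; C5 OH α; C6 NO2 β (equatorial) | C(OC[C@]1(O)[C@@H](OCc2ccccc2)[C@@H]3OC(C)(C)O[C@@H]3[C@H](O)[C@H]1[N+](=O)[O-])c4ccccc4 | intermediate
13 | potassium nitronate of 12 | C(OC[C@]1(O)[C@@H](OCc2ccccc2)[C@@H]3OC(C)(C)O[C@@H]3[C@H](O)C1=[N+]([O-])[O-])c4ccccc4.[K+] | intermediate (not isolated)
14 | ketone: C6 carbonyl; C1 OH β, CH2OBn α; C2 OBn β; C3/C4 acetonide α; C5 OH α | C(OC[C@]1(O)[C@@H](OCc2ccccc2)[C@@H]3OC(C)(C)O[C@@H]3[C@H](O)C1=O)c4ccccc4 | intermediate
15 | tetraol ketone: 14 without benzyl groups | OC[C@]1(O)[C@@H](O)[C@@H]2OC(C)(C)O[C@@H]2[C@H](O)C1=O | intermediate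
16 | tribenzoate ketone: benzoates on C7, C2 (β), C5 (α); C1 OH β; C3/C4 acetonide α; C6 carbonyl | O=C(OC[C@]1(O)[C@@H](OC(=O)c2ccccc2)[C@@H]3OC(C)(C)O[C@@H]3[C@H](OC(=O)c4ccccc4)C1=O)c5ccccc5 | intermediate
17 | 16 reduced at C6: C6 OH α (axial), trans to C1 OH | O=C(OC[C@]1(O)[C@@H](OC(=O)c2ccccc2)[C@@H]3OC(C)(C)O[C@@H]3[C@H](OC(=O)c4ccccc4)[C@@H]1O)c5ccccc5 | intermediate
18 | tetraol tribenzoate: C3 and C4 OH α (cis); C1 OH β; C6 OH α | O=C(OC[C@]1(O)[C@@H](OC(=O)c2ccccc2)[C@H](O)[C@H](O)[C@H](OC(=O)c3ccccc3)[C@@H]1O)c4ccccc4 | intermediate
19 | 3,4-cyclic thionocarbonate of 18 | O=C(OC[C@]1(O)[C@@H](OC(=O)c2ccccc2)[C@@H]3OC(=S)O[C@@H]3[C@H](OC(=O)c4ccccc4)[C@@H]1O)c5ccccc5 | intermediate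
20 | [(1R,2S,5S,6S)-2,5-bis(benzoyloxy)-1,6-dihydroxycyclohex-3-en-1-yl]methyl benzoate | O=C(OC[C@]1(O)[C@@H](OC(=O)c2ccccc2)C=C[C@H](OC(=O)c2ccccc2)[C@@H]1O)c1ccccc1 | target

## Step count and least certain steps

Total step count: 14. Longest linear sequence: 14 steps (1 → 20); nitromethane 10 enters at step 7.

**Step 7 (key step).**
- What may go wrong: closure onto the ketone may stay incomplete, since the ketone nitroaldol is the less favourable of the two additions. Discrimination at C1 may be insufficient, because it rests only on the size difference between CH2OBn and OH. Before the second addition, 9 may lose configuration by enolisation next to either carbonyl, or lose the acetonide oxygen by β-elimination.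
- Fallback (sets out from 7, returns at 12): the two additions are decoupled and their order reversed. Addition of 10, used as co-solvent, to the ketone of 7 under catalysis by 1,1,3,3-tetramethylguanidine gives the tertiary nitro alcohol F1, whose C1 epimers can be separated at this open-chain stage. Ozonolysis with PPh3 work-up gives the nitro aldehyde F2 (it may rest as its lactol). With Et3N, F2 closes quickly onto the aldehyde to give 12.

**Step 8.**
- What may go wrong: the nitronate may open by retro-nitroaldol or dehydrate across C5–C6 before it is oxidised. The α,α'-dihydroxy ketone may isomerise or eliminate across C5–C4 if any base remains.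
- Fallback (sets out from 12, returns at 14): the route avoids the nitronate. Reduction with Zn dust in AcOH/THF gives the amino diol F3. Transamination with 3,5-di-tert-butyl-1,2-benzoquinone, followed by hydrolysis of the rearranged imine with aqueous oxalic acid, gives 14.

**Step 11.**
- What may go wrong: the tertiary hydroxyl may fail to engage boron, giving no reaction at a ketone flanked by a quaternary centre. Alternatively the facial selectivity may be poor because some hydride arrives without direction.
- Fallback (sets out from 14, returns at 17): steric approach control before any ester is present. LiBH(s-Bu)3 in THF at −78 °C should attack C6 from the β face, because the axial C4 oxygen blocks the axial trajectory; this gives the triol F4. Hydrogenolysis over Pd/C gives the pentaol F5. Low-temperature benzoylation of the primary C7 and the equatorial C2 and C5 hydroxyls then leads to 17. This fallback reintroduces a selectivity demand: it must leave untouched the axial C6 hydroxyl, which is wedged between C1 and C5.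

**Step 13.**
- What may go wrong: the C6 hydroxyl may be thioacylated in competition, or the imidazole set free may promote benzoyl migration (C5 to C6, C2 to C3) before the thionocarbonate has closed.
- Fallback (sets out from 17, returns at 20): the C6 hydroxyl is masked before the diol is exposed. Levulinic acid with N,N'-dicyclohexylcarbodiimide and catalytic 4-(dimethylamino)pyridine gives the 6-O-levulinate F6. Aqueous CF3CO2H gives the diol F7, 1,1'-thiocarbonyldiimidazole the thionocarbonate F8, and the diazaphospholidine the alkene F9. Hydrazine acetate then removes the levulinate without touching the benzoates and gives 20.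

## Further compounds

F1 | step 7 | tertiary nitro alcohol: nitromethane adduct at the ketone of 7 (C1 configuration as in 12) | C=C[C@H]1OC(C)(C)O[C@H]1[C@H](OCc2ccccc2)[C@](O)(C[N+](=O)[O-])COCc3ccccc3
F2 | step 7 | nitro aldehyde: ozonolysis product of F1 | O=C[C@H]1OC(C)(C)O[C@H]1[C@H](OCc2ccccc2)[C@](O)(C[N+](=O)[O-])COCc3ccccc3
F3 | step 8 | amino diol: 12 with C6 NH2 (β) in place of NO2 | C(OC[C@]1(O)[C@@H](OCc2ccccc2)[C@@H]3OC(C)(C)O[C@@H]3[C@H](O)[C@H]1N)c4ccccc4
F4 | step 11 | triol: 14 reduced at C6 (C6 OH α) | C(OC[C@]1(O)[C@@H](OCc2ccccc2)[C@@H]3OC(C)(C)O[C@@H]3[C@H](O)[C@@H]1O)c4ccccc4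
F5 | step 11 | pentaol: F4 without benzyl groups | OC[C@]1(O)[C@@H](O)[C@@H]2OC(C)(C)O[C@@H]2[C@H](O)[C@@H]1O
F6 | step 13 | 6-O-levulinoyl derivative of 17 | O=C(OC[C@]1(O)[C@@H](OC(=O)c2ccccc2)[C@@H]3OC(C)(C)O[C@@H]3[C@H](OC(=O)c4ccccc4)[C@@H]1OC(=O)CCC(C)=O)c5ccccc5
F7 | step 13 | 3,4-diol from F6 | O=C(OC[C@]1(O)[C@@H](OC(=O)c2ccccc2)[C@H](O)[C@H](O)[C@H](OC(=O)c3ccccc3)[C@@H]1OC(=O)CCC(C)=O)c4ccccc4
F8 | step 13 | 3,4-cyclic thionocarbonate of F7 | O=C(OC[C@]1(O)[C@@H](OC(=O)c2ccccc2)[C@@H]3OC(=S)O[C@@H]3[C@H](OC(=O)c4ccccc4)[C@@H]1OC(=O)CCC(C)=O)c5ccccc5
F9 | step 13 | 6-O-levulinoyl derivative of 20 | O=C(OC[C@]1(O)[C@@H](OC(=O)c2ccccc2)C=C[C@H](OC(=O)c3ccccc3)[C@@H]1OC(=O)CCC(C)=O)c4ccccc4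
A1 | alternative 1 | iodobenzene | Ic1ccccc1
A2 | alternative 1 | (1S,2S)-3-iodocyclohexa-3,5-diene-1,2-diol | IC1=CC=C[C@H](O)[C@@H]1O
A3 | alternative 2 | (1-hydroxy-4-oxocyclohexa-2,5-dien-1-yl)methyl benzoate (achiral para-quinol) | O=C1C=CC(O)(COC(=O)c2ccccc2)C=C1
A4 | alternative 2 | 2,3-epoxy para-quinol, oxirane syn to the C1 hydroxyl | O=C(OC[C@]1(O)[C@H]2O[C@H]2C(=O)C=C1)c1ccccc1
A5 | alternative 3 | six-membered lactone: C7 carbonyl, ring oxygen on C4, C5/C6 acetonide, C1 p-methoxybenzyl ether, Z p-methoxybenzyl enol ether C3=C2 on C4 | O=C1O[C@@H](/C=C\OCc2ccc(OC)cc2)[C@@H]3OC(C)(C)O[C@@H]3[C@@H]1OCc4ccc(OC)cc4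
A6 | alternative 3 | 1,2-bis(p-methoxybenzyloxy)-5,6-O-isopropylidene-cyclohex-3-ene-1-carboxylic acid | OC(=O)[C@]1(OCc2ccc(OC)cc2)[C@@H](OCc3ccc(OC)cc3)C=C[C@@H]4OC(C)(C)O[C@H]14
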